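**Plan**

1. Numbering: carbocycle C1–C9 (C1 bears the exocyclic methylene, C2 and C6 are the ring-fusion carbons, C3–C5 complete the cyclopentane, C7–C9 the cyclohexane); C11 is the carbinol carbon on C5, Cq the epoxide carbon on C7.
2. Retrosynthesis: the five acyl–O bonds and the epoxide CH2–O bond are cut first, then C1=CH2 (back to a ketone), the C8–O and C9–O bonds (back to a C8=C9 alkene) and C8=C9 itself (metathesis of two vinyl groups).
3. The cyclopentane C2–C6 has trans hydrogens on C2 and C6 on either side of the oxygenated C3 and C4, so it is a reduced trans-4,5-disubstituted 2-hydroxycyclopentenone; it is opened at C2–C6 to an acyclic 2-(methoxymethoxy) dienone, which is cut at C2=C3 (aldol condensation), C4–C5 (vinyllithium acylation) and C6–C7 (alkynyl opening of an epoxy alcohol).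
4. Forward order: chain assembly, five-membered ring by Nazarov cyclisation, six-membered ring by ring-closing metathesis, then dihydroxylation, methylenation, staged acylation and epoxide closure.
5. Stereochemistry: Cq and C7 from a Sharpless epoxidation and its inverting opening; C11 from (S)-but-3-yn-2-ol; C6 from C7 by torquoselection and C2 from conrotation; C3 and C4 by hydride delivery anti to their neighbours and C5 by equilibration; C8/C9 by dihydroxylation anti to the C7 branch; the acyl stereocentres from (R)-2-methylbutanoic acid and ethyl (S)-lactate.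

Key step: step 16

Remark: the two 2-methylbutanoyl groups of the given structure read as (R); (S)-but-3-yn-2-ol, (R)-2-methylbutanoic acid and ethyl 3-bromo-2-oxobutanoate are taken as purchasable.

**Route**

Step 1
Reactants: 1 acrolein
Product: 2 ethyl (2E)-2-methylpenta-2,4-dienoate
Conditions: Ph3P=C(Me)CO2Et, CH2Cl2, 0 °C → rt
Reagents that add atoms: ethyl 2-(triphenylphosphoranylidene)propanoate, CCOC(=O)C(C)=P(c1ccccc1)(c1ccccc1)c1ccccc1
Why: Wittig olefination with a stabilised ylide should give the (E)-trisubstituted dienoate, the ester trans to the vinyl group.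

Step 2
Reactants: 2 ethyl (2E)-2-methylpenta-2,4-dienoate
Product: 3 (2E)-2-methylpenta-2,4-dien-1-ol
Conditions: i-Bu2AlH (2.2 equiv), CH2Cl2, −78 °C; aq. KNa tartrate
Reagents that add atoms: none
Why: Hydride reduction of the conjugated ester to the allylic alcohol by i-Bu2AlH (1,2-reduction) leaves the diene untouched.

Step 3
Reactants: 3 (2E)-2-methylpenta-2,4-dien-1-ol
Product: 4 [(2R,3R)-3-ethenyl-2-methyloxiran-2-yl]methanol
Conditions: Ti(OiPr)4 (10 mol%), D-(−)-diisopropyl tartrate (12 mol%), t-BuOOH, 4 Å molecular sieves, CH2Cl2, −20 °C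
Reagents that add atoms: tert-butyl hydroperoxide, CC(C)(C)OO
Why: Sharpless asymmetric epoxidation is confined to the allylic-alcohol double bond, and the D-tartrate ligand sets Cq and the future C7 as (R).

Step 4
Reactants: 5 (S)-but-3-yn-2-ol
Product: 6 1-{[(2S)-but-3-yn-2-yloxy]methyl}-4-methoxybenzene
Conditions: NaH, 4-MeOC6H4CH2Cl, Bu4NI (cat.), THF/DMF, 0 °C → rt
Reagents that add atoms: 4-methoxybenzyl chloride, COc1ccc(CCl)cc1
Why: Williamson etherification of the alkoxide protects the C11 hydroxyl without touching its stereocentre.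

Step 5
Reactants: 6 1-{[(2S)-but-3-yn-2-yloxy]methyl}-4-methoxybenzene; 4 [(2R,3R)-3-ethenyl-2-methyloxiran-2-yl]methanol
Product: 9 (2S,3R,6S)-3-ethenyl-6-[(4-methoxybenzyl)oxy]-2-methylhept-4-yne-1,2-diol, via lithium acetylide 7 (not isolated), via alkynylalane 8 (not isolated)
Conditions: 6, n-BuLi, toluene, −78 → 0 °C; Et2AlCl, 0 °C; then 4, 0 °C → rt; aq. KNa tartrate
Reagents that add atoms: n-butyllithium, [Li]CCCC (lithium only in 7); diethylaluminium chloride, CC[Al](Cl)CC (aluminium only in 8)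
Why: Alkynylalane opening of a 2,3-epoxy alcohol, in which the aluminium alkoxide of the primary hydroxyl steers SN2 attack to the allylic secondary carbon (C7) and away from the tertiary Cq, proceeds with inversion at C7 and retention at Cq.

Step 6
Reactants: 9 (2S,3R,6S)-3-ethenyl-6-[(4-methoxybenzyl)oxy]-2-methylhept-4-yne-1,2-diol
Product: 10 (4S)-4-{(3R,6S)-6-[(4-methoxybenzyl)oxy]hept-1-en-4-yn-3-yl}-2,2,4-trimethyl-1,3-dioxolane
Conditions: Me2C(OMe)2, PPTS (cat.), CH2Cl2, rt
Reagents that add atoms: 2,2-dimethoxypropane, COC(C)(C)OC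
Why: Acid-catalysed transketalisation ties the primary/tertiary 1,2-diol into an isopropylidene acetal.

Step 7
Reactants: 10 (4S)-4-{(3R,6S)-6-[(4-methoxybenzyl)oxy]hept-1-en-4-yn-3-yl}-2,2,4-trimethyl-1,3-dioxolane
Product: 12 (4S)-4-{(3R,4E,6S)-5-iodo-6-[(4-methoxybenzyl)oxy]hepta-1,4-dien-3-yl}-2,2,4-trimethyl-1,3-dioxolane, via vinylstannane 11 (not isolated)
Conditions: Bu3SnH, PdCl2(PPh3)2 (3 mol%), THF, 0 °C → rt; then I2, CH2Cl2, 0 °C
Reagents that add atoms: tributyltin hydride, CCCC[SnH](CCCC)CCCC (tin only in 11); iodine, II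
Why: Palladium-catalysed syn-hydrostannation of the propargylic ether should place tin on C5, next to the ether-bearing carbon and away from the congested C7, and iododestannylation with retention then gives the iodoalkene in which C7 and C11 are cis.

Step 8
Reactants: 13 methyl glycolate
Product: 14 methyl 2-(methoxymethoxy)acetate
Conditions: MeOCH2Cl, i-Pr2NEt, CH2Cl2, 0 °C → rt
Reagents that add atoms: chloromethyl methyl ether, COCCl
Why: O-alkylation with an α-chloro ether installs the methoxymethyl group that later leaves as a cation in the key step.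

Step 9
Reactants: 14 methyl 2-(methoxymethoxy)acetate
Product: 15 N-methoxy-2-(methoxymethoxy)-N-methylacetamide
Conditions: MeNH(OMe)·HCl, i-PrMgCl, THF, −20 °C
Reagents that add atoms: N,O-dimethylhydroxylamine hydrochloride, CNOC.Cl
Why: Aminolysis of the ester by the magnesium amide of N,O-dimethylhydroxylamine gives the Weinreb amide.

Step 10
Reactants: 12 (E)-C5 iodide; 15 N-methoxy-2-(methoxymethoxy)-N-methylacetamide
Product: 17 (3E,5R)-1-(methoxymethoxy)-3-{(1S)-1-[(4-methoxybenzyl)oxy]ethyl}-5-[(4S)-2,2,4-trimethyl-1,3-dioxolan-4-yl]hepta-3,6-dien-2-one, via vinyllithium 16 (not isolated)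
Conditions: t-BuLi (2.1 equiv), Et2O, −78 °C; then 15, −78 → −20 °C; aq. NH4Cl
Reagents that add atoms: tert-butyllithium, [Li]C(C)(C)C (lithium only in 16)
Why: Iodine–lithium exchange with retention of alkene geometry and acylation of the vinyllithium by the Weinreb amide, whose chelated adduct prevents over-addition, form the C4–C5 bond with C4 trans to C7.

Step 11
Reactants: 18 ethyl 3-bromo-2-oxobutanoate
Product: 19 ethyl 2-(1-bromoethyl)-1,3-dioxolane-2-carboxylate
Conditions: Me3SiOCH2CH2OSiMe3, Me3SiOTf (cat.), CH2Cl2, −78 → 0 °C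
Reagents that add atoms: 1,2-bis(trimethylsilyloxy)ethane, C[Si](C)(C)OCCO[Si](C)(C)C
Why: Silyl-transfer ketalisation of the ketone under aprotic conditions avoids bromide displacement and transesterification.

Step 12
Reactants: 19 ethyl 2-(1-bromoethyl)-1,3-dioxolane-2-carboxylate
Product: 20 ethyl 2-ethenyl-1,3-dioxolane-2-carboxylate
Conditions: KOt-Bu, THF, 0 °C
Reagents that add atoms: none
Why: E2 dehydrobromination of the α-bromo ketal gives the vinyl ketal, the ester having no α-hydrogen to enolise.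

Step 13
Reactants: 20 ethyl 2-ethenyl-1,3-dioxolane-2-carboxylate
Product: 21 2-ethenyl-1,3-dioxolane-2-carbaldehyde
Conditions: i-Bu2AlH (1.05 equiv), CH2Cl2, −78 °C; used as a solution
Reagents that add atoms: none
Why: Partial hydride reduction of an α,α-dialkoxy ester stops at the aldehyde because the chelated hemiacetal aluminate persists at −78 °C.

Step 14
Reactants: 17 (E)-enone; 21 2-ethenyl-1,3-dioxolane-2-carbaldehyde
Product: 23 aldol adduct: C2-hydroxy C3-(methoxymethoxy) C4-ketone (epimers at C2 and C3), via lithium enolate 22 (not isolated)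
Conditions: LiN(i-Pr)2, THF, −78 °C; then 21, −78 °C; aq. NH4Cl
Reagents that add atoms: lithium diisopropylamide, [Li]N(C(C)C)C(C)C (lithium only in 22)
Why: Kinetic deprotonation at the only α-position (C3) and aldol addition to the non-enolisable, highly electrophilic aldehyde form the C2–C3 bond, and the two new carbinol centres are erased in the next step.

Step 15
Reactants: 23 aldol adduct
Product: 25 (2Z,5E)-C2=C3(OCH2OMe)–C4(=O)–C5=C6 dienone, via mesylate 24 (not isolated)
Conditions: MeSO2Cl, Et3N, CH2Cl2, 0 °C; then DBU, rt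
Reagents that add atoms: methanesulfonyl chloride, CS(=O)(=O)Cl (retained only in 24)
Why: Mesylation and E1cB elimination (aldol condensation) should give the thermodynamically preferred (Z)-enol ether, in which the bulky C1 ketal stands anti to the C4 carbonyl.

Step 16
Reactants: 25 (2Z,5E)-dienone
Product: 26 diosphenol: trans-4,5-disubstituted 2-hydroxycyclopent-2-enone (C3 ketone; C4 enol; C2-H and C6-H trans)
Conditions: Sc(OTf)3 (0.2 equiv), MeCN, 0 °C → rt; aq. NaHCO3
Reagents that add atoms: none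
Why: Chelation of Sc(OTf)3 by the C4 carbonyl and the C3 ether oxygen gives a 3-oxidopentadienyl cation (C2 to C6) that closes by thermal 4π conrotatory electrocyclisation and forms the C2–C6 bond; the alkoxy-stabilised oxyallyl cation then expels the methoxymethyl cation from O3 instead of losing the C2 proton, so the product is the diosphenol with C3 as ketone and C4 as enol. The closest known reaction type is the Lewis-acid-catalysed Nazarov cyclisation of 2-alkoxy-1,4-dien-3-ones that ends in a 2-hydroxycyclopent-2-enone. The one ring formed, the cyclopentenone C2–C6, closes by a five-membered electrocyclic ring closure between the two termini of the pentadienyl cation. C6 is controlled by the adjacent C7 stereocentre: allylic 1,3-strain holds C7–H in the plane of C5=C6 towards the C5 side chain, the vinyl group and the quaternary dioxolane carbon then flank the two faces, and C2 bonds to the face away from the quaternary carbon. C2 is controlled by conrotation, because the C1 and C7 branches both stand anti to the carbonyl in the (2Z,5E)-dienone and therefore end up trans. The step needs torquoselectivity, loss of the oxygen substituent in preference to a proton and tolerance of two ketals; these rest on the biased C7 centre, on the ionisable methoxymethyl group in a base-free medium and on two-point binding of the mild Lewis acid to the α-alkoxy ketone.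

Step 17
Reactants: 26 diosphenol
Product: 27 O4-triethylsilyl enol ether of 26 (2-silyloxy enone)
Conditions: Et3SiCl, imidazole, CH2Cl2, 0 °C
Reagents that add atoms: chlorotriethylsilane, CC[Si](Cl)(CC)CC
Why: O-silylation of the acidic enol hydroxyl locks the diosphenol as one tautomer, which protects the C2 stereocentre and leaves C3 as the only carbonyl.

Step 18
Reactants: 27 2-silyloxy enone
Product: 28 C3 allylic alcohol (C3-OH cis to the C1 branch on C2)
Conditions: i-Bu2AlH, CH2Cl2, −78 °C
Reagents that add atoms: none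
Why: In this 1,2-reduction of the enone carbonyl the hydride attacks C3 anti to the neighbouring ketal-bearing branch on C2, so the new hydroxyl is cis to that branch.

Step 19
Reactants: 28 C3 allylic alcohol
Product: 29 C3 tert-butyldimethylsilyl ether of 28
Conditions: t-BuMe2SiOTf, 2,6-lutidine, CH2Cl2, −78 °C
Reagents that add atoms: tert-butyldimethylsilyl trifluoromethanesulfonate, CC(C)(C)[Si](C)(C)OS(=O)(=O)C(F)(F)F
Why: Silylation with a bulky silyl triflate gives a C3 ether that neither migrates nor lets C3 enolise at the ketone stage that follows.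

Step 20
Reactants: 29 bis-silyl compound
Product: 30 C4 ketone with C5-H (C11 branch trans to the C7 branch)
Conditions: K2CO3, MeOH, 0 °C → rt
Reagents that add atoms: none
Why: Methanolysis of the silyl enol ether (the alkyl silyl ether survives) releases the C4 ketone, and base-mediated epimerisation through the C4–C5 enolate should settle C5 in the thermodynamically favoured arrangement with the C11 branch trans to the C7 branch on C6.

Step 21
Reactants: 30 C4 ketone
Product: 31 β-hydroxy ketone (free C11 hydroxyl)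
Conditions: DDQ, CH2Cl2/pH 7 buffer, 0 °C
Reagents that add atoms: none
Why: Oxidative cleavage of the 4-methoxybenzyl ether by DDQ frees the C11 hydroxyl under neutral conditions, before a C4 hydroxyl exists that could be trapped as a cyclic acetal.

Step 22
Reactants: 31 β-hydroxy ketone
Product: 32 C4,C11-diol
Conditions: NaBH4, MeOH, −40 → 0 °C
Reagents that add atoms: none
Why: In this borohydride reduction of the ketone the hydride reaches C4 from the face opposite its two cis neighbours (the C3 silyloxy group and the C11 branch on C5), which completes the all-cis C3–C4–C5 array.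

Step 23
Reactants: 32 C4,C11-diol
Product: 33 C4,C11-diacetate
Conditions: Ac2O, DMAP, pyridine, rt
Reagents that add atoms: acetic anhydride, CC(=O)OC(C)=O
Why: DMAP-catalysed acetylation installs the final C4 and C11 acetates in one operation.

Step 24
Reactants: 33 C4,C11-diacetate
Product: 34 C3 alcohol
Conditions: HF·pyridine, pyridine, THF, 0 °C → rt
Reagents that add atoms: none
Why: Fluoride desilylation under buffered acidic conditions removes the only silyl ether without the acetyl migration from O4 that a basic fluoride source would invite.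

Step 25
Reactants: 34 C3 alcohol; 35 (R)-2-methylbutanoic acid
Product: 36 C3 (R)-2-methylbutanoate
Conditions: 35, DCC, DMAP, CH2Cl2, 0 °C → rt
Reagents that add atoms: none
Why: Steglich esterification acylates the hindered secondary alcohol without enolising the α-stereocentre of the acid.

Step 26
Reactants: 36 C3 (R)-2-methylbutanoate
Product: 38 trans-fused bicyclic enone (C1 ketone conjugated to C8=C9), via ring-closed ketal 37 (not isolated)
Conditions: second-generation Grubbs catalyst RuCl2(=CHPh)(PCy3)(H2IMes) (5 mol%), CH2Cl2, 40 °C; then PPTS, acetone/H2O, 50 °C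
Reagents that add atoms: water, O
Why: Ring-closing metathesis of the two vinyl groups closes the trans-fused cyclohexene at C8=C9, and the now allylic dioxolane is hydrolysed in wet acetone, where the isopropylidene acetal is retained.

Step 27
Reactants: 38 bicyclic enone
Product: 39 C8,C9-dihydroxy ketone
Conditions: OsO4 (5 mol%), N-methylmorpholine N-oxide, citric acid, t-BuOH/H2O, rt
Reagents that add atoms: osmium tetroxide, O=[Os](=O)(=O)=O (catalytic oxygen carrier); N-methylmorpholine N-oxide, C[N+]1([O-])CCOCC1; water, O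
Why: Catalytic syn-dihydroxylation of the enone double bond at acidic pH should occur on the C8=C9 face anti to the quaternary dioxolane branch on the allylic C7, giving the two hydroxyls cis to each other and trans to that branch.

Step 28
Reactants: 39 C8,C9-dihydroxy ketone
Product: 40 C1-methylene C8,C9-diol
Conditions: Zn, CH2Br2, TiCl4, THF/CH2Cl2, 0 °C → rt
Reagents that add atoms: dibromomethane, BrCBr
Why: Takai–Lombardo methylenation is non-basic and tolerates hydroxyl and ester groups, so C2 and C9 should not epimerise and the β-acyloxy group at C3 should not eliminate.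

Step 29
Reactants: 40 C1-methylene C8,C9-diol; 35 (R)-2-methylbutanoic acid
Product: 42 C8 (R)-2-methylbutanoate of 40, via acid chloride 41 (not isolated)
Conditions: 35, (COCl)2, DMF (cat.), CH2Cl2, 0 °C → rt; then 40, Me2SnCl2 (5 mol%), i-Pr2NEt, THF, 0 °C → rt
Reagents that add atoms: oxalyl chloride, O=C(Cl)C(Cl)=O (chlorine only in 41)
Why: Dimethyltin dichloride-catalysed monoacylation of a cis-1,2-diol through its stannylene chelate should acylate the equatorial C8 oxygen and leave the axial allylic C9 hydroxyl, as known for cis-diols of pyranosides.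

Step 30
Reactants: 43 ethyl (S)-lactate
Product: 44 ethyl (2S)-2-[(triethylsilyl)oxy]propanoate
Conditions: Et3SiCl, imidazole, CH2Cl2, 0 °C → rt
Reagents that add atoms: chlorotriethylsilane, CC[Si](Cl)(CC)CC
Why: Silyl protection of the secondary alcohol gives an ether that survives organomagnesium reagents and is later removed by mild aqueous acid.

Step 31
Reactants: 44 ethyl (2S)-2-[(triethylsilyl)oxy]propanoate
Product: 46 (3S)-3-[(triethylsilyl)oxy]butan-2-one, via Weinreb amide 45 (not isolated)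
Conditions: MeNH(OMe)·HCl, i-PrMgCl, THF, −20 °C; then MeMgBr, 0 °C; aq. NH4Cl
Reagents that add atoms: N,O-dimethylhydroxylamine hydrochloride, CNOC.Cl (retained only in 45); methylmagnesium bromide, C[Mg]Br
Why: Weinreb ketone synthesis in one flask (ester aminolysis, then Grignard addition to the chelated amide) gives the methyl ketone without over-addition or α-epimerisation.

Step 32
Reactants: 46 (3S)-3-[(triethylsilyl)oxy]butan-2-one
Product: 47 ethyl (2E,4S)-3-methyl-4-[(triethylsilyl)oxy]pent-2-enoate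
Conditions: (EtO)2P(O)CH2CO2Et, NaH, THF, 0 °C → rt
Reagents that add atoms: triethyl phosphonoacetate, CCOC(=O)CP(=O)(OCC)OCC
Why: Horner–Wadsworth–Emmons olefination of the methyl ketone should favour the (E)-enoate, the ester trans to the branched silyloxyethyl group.

Step 33
Reactants: 47 ethyl (2E,4S)-3-methyl-4-[(triethylsilyl)oxy]pent-2-enoate
Product: 48 (2E,4S)-3-methyl-4-[(triethylsilyl)oxy]pent-2-enoic acid
Conditions: LiOH, THF/H2O, 0 °C → rt; then aq. HCl to pH 4, 0 °C
Reagents that add atoms: lithium hydroxide, [Li+].[OH-]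
Why: Saponification of the ethyl ester should spare the secondary silyl ether under cold hydroxide and brief mild acidification.

Step 34
Reactants: 42 C8 (R)-2-methylbutanoate; 48 (2E,4S)-3-methyl-4-[(triethylsilyl)oxy]pent-2-enoic acid
Product: 50 silyl-protected pentaester acetonide, via mixed anhydride 49 (not isolated)
Conditions: 48, 2,4,6-Cl3C6H2COCl, Et3N, THF, rt; then 42, DMAP, toluene, rt
Reagents that add atoms: 2,4,6-trichlorobenzoyl chloride, O=C(Cl)c1c(Cl)cc(Cl)cc1Cl (retained only in 49)
Why: Yamaguchi esterification activates the enoic acid as a mixed anhydride that acylates the hindered axial allylic C9 hydroxyl under DMAP catalysis.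

Step 35
Reactants: 50 silyl-protected pentaester acetonide
Product: 51 pentaester triol (Cq-OH, CH2OH and side-chain OH free)
Conditions: AcOH/THF/H2O (3:1:1), 40 °C
Reagents that add atoms: none
Why: Mild aqueous acid hydrolyses the isopropylidene acetal and the triethylsilyl ether together while the five esters and the exocyclic alkene should remain intact.

Step 36
Reactants: 51 pentaester triol
Product: 53 CNP0282336.1 (target), via primary tosylate 52 (not isolated)
Conditions: TsCl, Et3N, Bu2SnO (5 mol%), CH2Cl2, 0 °C; then DBU, rt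
Reagents that add atoms: p-toluenesulfonyl chloride, Cc1ccc(S(=O)(=O)Cl)cc1 (retained only in 52)
Why: Tin-catalysed selective sulfonylation of the primary hydroxyl of the 1,2-diol and intramolecular Williamson displacement by the tertiary alkoxide close the epoxide with retention at Cq, since the tertiary C–O bond is never broken.

**Compound list**

1 | acrolein | C=CC=O | starting material
2 | ethyl (2E)-2-methylpenta-2,4-dienoate | C=C/C=C(\C)C(=O)OCC | intermediate
3 | (2E)-2-methylpenta-2,4-dien-1-ol | C=C/C=C(\C)CO | intermediate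
4 | [(2R,3R)-3-ethenyl-2-methyloxiran-2-yl]methanol | C=C[C@H]1O[C@]1(C)CO | intermediate
5 | (S)-but-3-yn-2-ol | C#C[C@H](C)O | starting material
6 | 1-{[(2S)-but-3-yn-2-yloxy]methyl}-4-methoxybenzene | C#C[C@H](C)OCc1ccc(OC)cc1 | intermediate
7 | lithium acetylide of 6 | [Li]C#C[C@H](C)OCc1ccc(OC)cc1 | intermediate
8 | diethyl(alkynyl)alane of 6 | CC[Al](CC)C#C[C@H](C)OCc1ccc(OC)cc1 | intermediate
9 | (2S,3R,6S)-3-ethenyl-6-[(4-methoxybenzyl)oxy]-2-methylhept-4-yne-1,2-diol | C=C[C@H](C#C[C@H](C)OCc1ccc(OC)cc1)[C@](C)(O)CO | intermediate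
10 | (4S)-4-{(3R,6S)-6-[(4-methoxybenzyl)oxy]hept-1-en-4-yn-3-yl}-2,2,4-trimethyl-1,3-dioxolane | C=C[C@H](C#C[C@H](C)OCc1ccc(OC)cc1)[C@@]2(C)COC(C)(C)O2 | intermediate
11 | vinylstannane: 10 after syn addition of H to C6 and Bu3Sn to C5 | C=C[C@H](/C=C(/[Sn](CCCC)(CCCC)CCCC)[C@H](C)OCc1ccc(OC)cc1)[C@@]2(C)COC(C)(C)O2 | intermediate
12 | (4S)-4-{(3R,4E,6S)-5-iodo-6-[(4-methoxybenzyl)oxy]hepta-1,4-dien-3-yl}-2,2,4-trimethyl-1,3-dioxolane | C=C[C@H](/C=C(/I)[C@H](C)OCc1ccc(OC)cc1)[C@@]2(C)COC(C)(C)O2 | intermediate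
13 | methyl glycolate | COC(=O)CO | starting material
14 | methyl 2-(methoxymethoxy)acetate | COCOCC(=O)OC | intermediate
15 | N-methoxy-2-(methoxymethoxy)-N-methylacetamide | COCOCC(=O)N(C)OC | intermediate
16 | C5 vinyllithium from 12 (alkene geometry retained) | C=C[C@H](/C=C(/[Li])[C@H](C)OCc1ccc(OC)cc1)[C@@]2(C)COC(C)(C)O2 | intermediate
17 | (3E,5R)-1-(methoxymethoxy)-3-{(1S)-1-[(4-methoxybenzyl)oxy]ethyl}-5-[(4S)-2,2,4-trimethyl-1,3-dioxolan-4-yl]hepta-3,6-dien-2-one | C=C[C@H](/C=C(/C(=O)COCOC)[C@H](C)OCc1ccc(OC)cc1)[C@@]2(C)COC(C)(C)O2 | intermediate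
18 | ethyl 3-bromo-2-oxobutanoate (racemic) | CCOC(=O)C(=O)C(C)Br | starting material
19 | ethyl 2-(1-bromoethyl)-1,3-dioxolane-2-carboxylate (racemic) | CCOC(=O)C1(C(C)Br)OCCO1 | intermediate
20 | ethyl 2-ethenyl-1,3-dioxolane-2-carboxylate | CCOC(=O)C1(C=C)OCCO1 | intermediate
21 | 2-ethenyl-1,3-dioxolane-2-carbaldehyde | O=CC1(C=C)OCCO1 | intermediate
22 | lithium enolate of 17 (C3=C4–OLi) | C=C[C@H](/C=C(/C(O[Li])=COCOC)[C@H](C)OCc1ccc(OC)cc1)[C@@]2(C)COC(C)(C)O2 | intermediate
23 | aldol adduct of 17 and 21: C2-hydroxy C3-(methoxymethoxy) C4-ketone, epimers at C2 and C3 | C=CC1(OCCO1)C(O)C(OCOC)C(=O)/C([C@H](C)OCc2ccc(OC)cc2)=C/[C@H]([C@@]3(C)COC(C)(C)O3)C=C | intermediate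
24 | C2 methanesulfonate of 23 | C=CC1(OCCO1)C(OS(C)(=O)=O)C(OCOC)C(=O)/C([C@H](C)OCc2ccc(OC)cc2)=C/[C@H]([C@@]3(C)COC(C)(C)O3)C=C | intermediate
25 | (2Z,5E)-dienone: C1 vinyl ketal, C2=C3 methoxymethyl enol ether, C4 ketone, C5=C6 alkene with the C11 ether on C5 and the C7 vinyl/dioxolane branch on C6 | C=CC1(OCCO1)/C=C(OCOC)/C(=O)/C([C@H](C)OCc2ccc(OC)cc2)=C/[C@H]([C@@]3(C)COC(C)(C)O3)C=C | intermediate
26 | diosphenol: 2-hydroxycyclopent-2-enone with C3 ketone, C4 enol, C2-H and C6-H trans | C=CC1(OCCO1)[C@@H]2C(=O)C(O)=C([C@H](C)OCc3ccc(OC)cc3)[C@H]2[C@H]([C@@]4(C)COC(C)(C)O4)C=C | intermediate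
27 | O4-triethylsilyl enol ether of 26 | C=CC1(OCCO1)[C@@H]2C(=O)C(O[Si](CC)(CC)CC)=C([C@H](C)OCc3ccc(OC)cc3)[C@H]2[C@H]([C@@]4(C)COC(C)(C)O4)C=C | intermediate
28 | C3 allylic alcohol, hydroxyl cis to the C1 branch | C=CC1(OCCO1)[C@@H]2[C@H](O)C(O[Si](CC)(CC)CC)=C([C@H](C)OCc3ccc(OC)cc3)[C@H]2[C@H]([C@@]4(C)COC(C)(C)O4)C=C | intermediate
29 | C3 tert-butyldimethylsilyl ether of 28 | C=CC1(OCCO1)[C@@H]2[C@H](O[Si](C)(C)C(C)(C)C)C(O[Si](CC)(CC)CC)=C([C@H](C)OCc3ccc(OC)cc3)[C@H]2[C@H]([C@@]4(C)COC(C)(C)O4)C=C | intermediate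
30 | C4 ketone, C5-H with the C11 branch trans to the C7 branch | C=CC1(OCCO1)[C@@H]2[C@H](O[Si](C)(C)C(C)(C)C)C(=O)[C@H]([C@H](C)OCc3ccc(OC)cc3)[C@H]2[C@H]([C@@]4(C)COC(C)(C)O4)C=C | intermediate
31 | β-hydroxy ketone (C11-OH free) | C=CC1(OCCO1)[C@@H]2[C@H](O[Si](C)(C)C(C)(C)C)C(=O)[C@H]([C@H](C)O)[C@H]2[C@H]([C@@]3(C)COC(C)(C)O3)C=C | intermediate
32 | C4,C11-diol, all-cis C3–C4–C5 | C=CC1(OCCO1)[C@@H]2[C@H](O[Si](C)(C)C(C)(C)C)[C@H](O)[C@H]([C@H](C)O)[C@H]2[C@H]([C@@]3(C)COC(C)(C)O3)C=C | intermediate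
33 | C4,C11-diacetate | C=CC1(OCCO1)[C@@H]2[C@H](O[Si](C)(C)C(C)(C)C)[C@H](OC(C)=O)[C@H]([C@H](C)OC(C)=O)[C@H]2[C@H]([C@@]3(C)COC(C)(C)O3)C=C | intermediate
34 | C3 alcohol | C=CC1(OCCO1)[C@@H]2[C@H](O)[C@H](OC(C)=O)[C@H]([C@H](C)OC(C)=O)[C@H]2[C@H]([C@@]3(C)COC(C)(C)O3)C=C | intermediate
35 | (R)-2-methylbutanoic acid | CC[C@@H](C)C(=O)O | starting material
36 | C3 (R)-2-methylbutanoate, monocyclic diene | C=CC1(OCCO1)[C@@H]2[C@H](OC(=O)[C@H](C)CC)[C@H](OC(C)=O)[C@H]([C@H](C)OC(C)=O)[C@H]2[C@H]([C@@]3(C)COC(C)(C)O3)C=C | intermediate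
37 | ring-closed ketal: trans-fused bicycle with C8=C9 and the C1 dioxolane | C12(OCCO1)[C@@H]3[C@H](OC(=O)[C@H](C)CC)[C@H](OC(C)=O)[C@H]([C@H](C)OC(C)=O)[C@H]3[C@H]([C@@]4(C)COC(C)(C)O4)C=C2 | intermediate
38 | trans-fused bicyclic enone (C1 ketone, C8=C9) | O=C1[C@@H]2[C@H](OC(=O)[C@H](C)CC)[C@H](OC(C)=O)[C@H]([C@H](C)OC(C)=O)[C@H]2[C@H]([C@@]3(C)COC(C)(C)O3)C=C1 | intermediate
39 | C8,C9-dihydroxy ketone | O=C1[C@@H]2[C@H](OC(=O)[C@H](C)CC)[C@H](OC(C)=O)[C@H]([C@H](C)OC(C)=O)[C@H]2[C@H]([C@@]3(C)COC(C)(C)O3)[C@@H](O)[C@H]1O | intermediate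
40 | C1-methylene C8,C9-diol | C=C1[C@@H]2[C@H](OC(=O)[C@H](C)CC)[C@H](OC(C)=O)[C@H]([C@H](C)OC(C)=O)[C@H]2[C@H]([C@@]3(C)COC(C)(C)O3)[C@@H](O)[C@H]1O | intermediate
41 | (R)-2-methylbutanoyl chloride | CC[C@@H](C)C(Cl)=O | intermediate
42 | C8 (R)-2-methylbutanoate, C9-OH free | C=C1[C@@H]2[C@H](OC(=O)[C@H](C)CC)[C@H](OC(C)=O)[C@H]([C@H](C)OC(C)=O)[C@H]2[C@H]([C@@]3(C)COC(C)(C)O3)[C@@H](OC(=O)[C@H](C)CC)[C@H]1O | intermediate
43 | ethyl (S)-lactate | CCOC(=O)[C@H](C)O | starting material
44 | ethyl (2S)-2-[(triethylsilyl)oxy]propanoate | CCOC(=O)[C@H](C)O[Si](CC)(CC)CC | intermediate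
45 | (2S)-N-methoxy-N-methyl-2-[(triethylsilyl)oxy]propanamide | CON(C)C(=O)[C@H](C)O[Si](CC)(CC)CC | intermediate
46 | (3S)-3-[(triethylsilyl)oxy]butan-2-one | CC(=O)[C@H](C)O[Si](CC)(CC)CC | intermediate
47 | ethyl (2E,4S)-3-methyl-4-[(triethylsilyl)oxy]pent-2-enoate | CCOC(=O)/C=C(\C)[C@H](C)O[Si](CC)(CC)CC | intermediate
48 | (2E,4S)-3-methyl-4-[(triethylsilyl)oxy]pent-2-enoic acid | OC(=O)/C=C(\C)[C@H](C)O[Si](CC)(CC)CC | intermediate
49 | mixed anhydride of 48 with 2,4,6-trichlorobenzoic acid | O=C(OC(=O)/C=C(\C)[C@H](C)O[Si](CC)(CC)CC)c1c(Cl)cc(Cl)cc1Cl | intermediate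
50 | silyl-protected pentaester acetonide | C=C1[C@@H]2[C@H](OC(=O)[C@H](C)CC)[C@H](OC(C)=O)[C@H]([C@H](C)OC(C)=O)[C@H]2[C@H]([C@@]3(C)COC(C)(C)O3)[C@@H](OC(=O)[C@H](C)CC)[C@H]1OC(=O)/C=C(\C)[C@H](C)O[Si](CC)(CC)CC | intermediate
51 | pentaester triol | C=C1[C@@H]2[C@H](OC(=O)[C@H](C)CC)[C@H](OC(C)=O)[C@H]([C@H](C)OC(C)=O)[C@H]2[C@H]([C@](C)(O)CO)[C@@H](OC(=O)[C@H](C)CC)[C@H]1OC(=O)/C=C(\C)[C@H](C)O | intermediate
52 | primary p-toluenesulfonate of 51 | C=C1[C@@H]2[C@H](OC(=O)[C@H](C)CC)[C@H](OC(C)=O)[C@H]([C@H](C)OC(C)=O)[C@H]2[C@H]([C@](C)(O)COS(=O)(=O)c3ccc(C)cc3)[C@@H](OC(=O)[C@H](C)CC)[C@H]1OC(=O)/C=C(\C)[C@H](C)O | intermediate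
53 | CNP0282336.1 | C=C1[C@@H]2[C@H](OC(=O)[C@H](C)CC)[C@H](OC(C)=O)[C@H]([C@H](C)OC(C)=O)[C@H]2[C@H]([C@@]2(C)CO2)[C@@H](OC(=O)[C@H](C)CC)[C@H]1OC(=O)/C=C(\C)[C@H](C)O | target

**Step count and risks**

Total steps: 36. Longest linear sequence: 26 steps (steps 1–3, 5–7, 10, 14–29, 34–36).

Steps most likely to fail:

Step 16 (Nazarov cyclisation). The Lewis acid may ionise the doubly allylic dioxolane or the isopropylidene acetal instead of activating the ketone. The oxyallyl cation may lose the C2 proton in place of the methoxymethyl group, which would erase C2. The new bond may form on the wrong face of C6, and the chelating diosphenol may hold the catalyst back. The fallback sets out from iodide 12 and removes both the Lewis acid and the oxygen leaving group. The vinyllithium from 12 is acylated with 2-[(tert-butyldimethylsilyl)oxy]-N-methoxy-N-methylacetamide to give the silyloxymethyl enone F1. Aldol addition of its lithium enolate to aldehyde 21 gives the adduct F2, and mesylation with DBU elimination gives the 2-silyloxy dienone F3. Buffered fluoride (Bu4NF, AcOH, −78 °C) releases the α-ketoenone F4. Its enol is cyclised on triethylamine-treated silica gel (Nazarov cyclisation of an α-diketone), and the enol oxygen simply ketonises. The route is rejoined at diosphenol 26.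

Step 7 (hydrostannation/iodination). Tin may be delivered to C6 instead of C5, or the stannane may be protodestannylated, so the wrong iodoalkene or the simple alkene would form. The fallback sets out from acetonide 10 and uses a hydroxyl-directed hydrometalation. DDQ removes the 4-methoxybenzyl group to give the propargylic alcohol F5. Titanocene-catalysed syn-hydromagnesiation (i-BuMgCl, Cp2TiCl2 cat., Et2O), in which the magnesium alkoxide directs the metal to the proximal carbon C5, is followed by iodinolysis to give the iodo allylic alcohol F6. Re-etherification (NaH, 4-methoxybenzyl chloride) returns iodide 12.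

Step 28 (methylenation of the unprotected dihydroxy ketone). Retro-aldol opening of the C8–C9 bond or β-elimination may occur on the Lewis-acidic reagent, or the hindered, chelated carbonyl may not react. The fallback sets out from dihydroxy ketone 39 and masks the diol first. Et3SiOTf with 2,6-lutidine gives the bis(triethylsilyl) ether F7. Methylenation of F7 (Zn/CH2Br2/TiCl4, or Cp2TiMe2 in toluene at 70 °C if the carbonyl is too hindered) gives the methylene compound F8. HF·pyridine then removes both silyl groups and returns diol 40.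

**Further compounds**

F1 | step 16 | (3E,5R)-1-[(tert-butyldimethylsilyl)oxy]-3-{(1S)-1-[(4-methoxybenzyl)oxy]ethyl}-5-[(4S)-2,2,4-trimethyl-1,3-dioxolan-4-yl]hepta-3,6-dien-2-one | C=C[C@H](/C=C(/C(=O)CO[Si](C)(C)C(C)(C)C)[C@H](C)OCc1ccc(OC)cc1)[C@@]2(C)COC(C)(C)O2
F2 | step 16 | aldol adduct of F1 and 21 (C2-hydroxy C3-silyloxy C4-ketone, epimers at C2 and C3) | C=CC1(OCCO1)C(O)C(O[Si](C)(C)C(C)(C)C)C(=O)/C([C@H](C)OCc2ccc(OC)cc2)=C/[C@H]([C@@]3(C)COC(C)(C)O3)C=C
F3 | step 16 | (2Z,5E)-2-silyloxy dienone (silyl analogue of 25) | C=CC1(OCCO1)/C=C(O[Si](C)(C)C(C)(C)C)/C(=O)/C([C@H](C)OCc2ccc(OC)cc2)=C/[C@H]([C@@]3(C)COC(C)(C)O3)C=C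
F4 | step 16 | α-ketoenone (C3,C4-diketone with the C5=C6 alkene) | C=CC1(OCCO1)CC(=O)C(=O)/C([C@H](C)OCc2ccc(OC)cc2)=C/[C@H]([C@@]3(C)COC(C)(C)O3)C=C
F5 | step 7 | propargylic alcohol (10 without the 4-methoxybenzyl group) | C=C[C@H](C#C[C@H](C)O)[C@@]2(C)COC(C)(C)O2
F6 | step 7 | (E)-C5-iodo allylic alcohol (12 without the 4-methoxybenzyl group) | C=C[C@H](/C=C(/I)[C@H](C)O)[C@@]2(C)COC(C)(C)O2
F7 | step 28 | C8,C9-bis(triethylsilyl) ether of 39 | O=C1[C@@H]2[C@H](OC(=O)[C@H](C)CC)[C@H](OC(C)=O)[C@H]([C@H](C)OC(C)=O)[C@H]2[C@H]([C@@]3(C)COC(C)(C)O3)[C@@H](O[Si](CC)(CC)CC)[C@H]1O[Si](CC)(CC)CC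
F8 | step 28 | C8,C9-bis(triethylsilyl) ether of 40 | C=C1[C@@H]2[C@H](OC(=O)[C@H](C)CC)[C@H](OC(C)=O)[C@H]([C@H](C)OC(C)=O)[C@H]2[C@H]([C@@]3(C)COC(C)(C)O3)[C@@H](O[Si](CC)(CC)CC)[C@H]1O[Si](CC)(CC)CC
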